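Readings and results stem from a simulated flask with constants of no real substance, noise included.

**Flask and question**

- How much does the rate of making product change, at a fixed conversion of the substrate, when the charge of free catalyst is changed?

| setting | Sunday's | flask |
|---|---|---|
| substrate | 2 M | 2.0 M |
| free catalyst | 0.05 mol% | 0.1 mol% |
| remark | run made earlier |  |

- Sunday's (time / h: product / %): 3.00: 2.5; 4.00: 2.9; 6.00: 4.5; 10.0: 5.7; 15.0: 6.4; 25.0: 9.2; 40.0: 11.7

(scatter of a reading: 0.5 percentage points)

- what may be going on: substrate + free catalyst <-> catalyst intermediate A; catalyst intermediate A <-> catalyst intermediate B; catalyst intermediate B -> free catalyst + product; free catalyst <-> dormant form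
- no earlier run changes the charge of free catalyst; that part of a forecast is a guess

1. factor on the rate of making product when 10% of the substrate are converted if free catalyst is charged twice over
2. factor on the rate when 10% of the substrate are converted if free catalyst is charged at 0.02 mol% instead

**Reckoning, one process at a time**

- Take the working round first: free catalyst, catalyst intermediate A and catalyst intermediate B turn substrate over, and each step written is first order in catalyst. The rate then follows one concentration, that of working catalyst, and the charge by itself gives factors of 2 and 0.200.
- Now add the dormant form, an off-cycle state. Sunday's first 3.00 h ran 3.93 times as fast as the stretch from 15.0 h to 40.0 h, although 88.3% of the substrate remained at the last reading. Counting the opening rate as full, the late rate over the opening rate, the relaxed working share of the catalyst, reads 0.254, with the scatter of these readings.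
- Relaxation is taken to run on the clock, while conversion runs with the charge. The flask reaches 10% at the hour when Sunday's run stood at 5.00%, between 6.00 h and 10.0 h. Sunday's rate from 4.00 h to 10.0 h puts the working share there at 0.560.
- A doubled charge of the flask corresponds to Sunday's 2.50%, read at 3.00 h, where the share reads 0.900. This gives a factor of 3.21.
- A charge of 0.02 mol% corresponds to Sunday's 25.0%, beyond the last reading, so the relaxed share is taken, and the factor on the rate reckons to 0.0909.

**Forecast and result**

- The forecast stands at 2.9 and 0.4, lower than this reckoning on the first number and higher on the second, and remarks: “Order in catalyst is untested, so ranges are wide”.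
- The simulation gives 2.87 and 0.0940.

    substrate + free catalyst ⇌ catalyst intermediate A (K = 0.440 M⁻¹, k = 0.353 M⁻¹ min⁻¹)
    catalyst intermediate A ⇌ catalyst intermediate B (K = 13.0, k = 1.97 min⁻¹)
    catalyst intermediate B → free catalyst + product (k = 0.870 min⁻¹)
    free catalyst ⇌ dormant form (K = 5.54, k = 0.00254 min⁻¹)

- At 1.54 d in the flask, catalyst intermediate B has a half-life of 0.013 h by its step to product, far shorter than the 0.19 d of free catalyst by its forward step to the dormant form. The flask's forms other than the dormant form hold 51.2% of the catalyst at 0.383 d and 21.0% at 5.00 d. If the rate follows those forms at equal substrate, the simulated factor for 0.02 mol%, taken through that 51.2%, puts their share at 10% conversion in the flask charged at 0.02 mol% at 0.240, where Sunday's run read 0.254.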